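## Retrosynthetic overview

1. Target 25 comes from ketone 19 by enolate hydroxylation trans to the side chain, senecioylation of that hydroxyl, and exchange of the side-chain silyl ether for acetate.
2. Ketone 19 comes from a rhodium-catalysed asymmetric 1,4-addition of alkenylboronate 8 to epoxy enone 18, which forms the ring–side-chain bond cis to the oxirane oxygen.
3. Epoxy enone 18 comes from the key step: a one-carbon ring expansion of epoxy cyclopentanone 12 with dibromomethane (β-oxido carbenoid 1,2-shift), with the resulting enolate dehydrogenated in the same flask.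
4. Ketone 12 comes from 2-methylcyclopent-2-en-1-one by CBS reduction, hydroxyl-directed epoxidation and oxidation. Boronate 8 comes from 4-methylpent-3-enal by asymmetric alkynylation, silylation and α-selective protoboration.
5. Ring order: the oxirane is made first, on the five-membered ring; the six-membered carbocycle then arises by ring expansion. No other ring is formed.

Assumption: compounds 1, 3, 9, 13 and 22 are bought; "cis" and "trans" refer to the target SMILES, in which the side chain is cis to the oxirane oxygen and trans to the senecioate.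

## Route

Step 1
Reactants: 1 4-methylpent-3-en-1-ol
Product: 2 4-methylpent-3-enal
Conditions: Dess–Martin periodinane, NaHCO3, CH2Cl2, 0 °C; used as a crude solution
Reagents that add atoms: none
Why: Dess–Martin oxidation of the homoallylic primary alcohol under buffered, non-basic conditions gives the β,γ-unsaturated aldehyde without moving the double bond into conjugation; no stereocenter is involved.

Step 2
Reactants: 2 4-methylpent-3-enal; 3 ethynyltrimethylsilane
Product: 6 (3R)-6-methylhept-5-en-1-yn-3-ol, via alkynylzinc reagent 4 (not isolated), via C-silylated alkynol 5 (not isolated)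
Conditions: Me2Zn, ProPhenol ligand (10 mol %, the enantiomer that gives the 3R carbinol, checked by Mosher ester), Ph3P=O (20 mol %), toluene, 0 °C, slow addition of 2; then K2CO3, MeOH, 23 °C
Reagents that add atoms: none
Why: Zinc–ProPhenol catalysed asymmetric alkynylation (Trost-type alkynylzinc addition) sets the carbinol stereocenter by ligand-controlled face selection at the aldehyde, and methanolysis of the C–Si bond then frees the terminal alkyne.

Step 3
Reactants: 6 (3R)-6-methylhept-5-en-1-yn-3-ol
Product: 7 triethyl{[(3R)-6-methylhept-5-en-1-yn-3-yl]oxy}silane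
Conditions: Et3SiCl, imidazole, CH2Cl2, 0 °C
Reagents that add atoms: chlorotriethylsilane CC[Si](Cl)(CC)CC
Why: Standard silylation; the silyl ether is a poor β-leaving group on the later alkenylrhodium species (an acetate would be lost to an allene) and keeps this oxygen distinct from the ring hydroxyl; the stereocenter is untouched.

Step 4
Reactants: 7 triethyl{[(3R)-6-methylhept-5-en-1-yn-3-yl]oxy}silane
Product: 8 triethyl{[(3R)-6-methyl-2-(4,4,5,5-tetramethyl-1,3,2-dioxaborolan-2-yl)hepta-1,5-dien-3-yl]oxy}silane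
Conditions: (SIMes)CuCl (5 mol %; SIMes = 1,3-dimesitylimidazolidin-2-ylidene), NaOt-Bu (5 mol %), B2pin2, MeOH, THF, −50 to −15 °C
Reagents that add atoms: bis(pinacolato)diboron CC1(C)OB(OC1(C)C)B1OC(C)(C)C(C)(C)O1
Why: NHC–copper-catalysed protoboration: the copper–boryl species adds across the terminal alkyne with boron on the internal carbon (the α-selectivity of N-aryl carbene copper catalysts with propargylic ethers) and methanol protonates the alkenylcopper, giving the 1,1-disubstituted alkenylboronate without touching the stereocenter or the trisubstituted alkene.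

Step 5
Reactants: 9 2-methylcyclopent-2-en-1-one
Product: 10 (1R)-2-methylcyclopent-2-en-1-ol
Conditions: (S)-2-methyl-CBS-oxazaborolidine (10 mol %), BH3·SMe2, THF, −30 °C; MeOH quench
Reagents that add atoms: none
Why: Corey–Bakshi–Shibata reduction: the oxazaborolidine–borane complex treats the α-substituted alkene carbon as the large group and delivers hydride 1,2 to one carbonyl face, giving the (R)-allylic alcohol.

Step 6
Reactants: 10 (1R)-2-methylcyclopent-2-en-1-ol
Product: 11 (1R,2R,5S)-1-methyl-6-oxabicyclo[3.1.0]hexan-2-ol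
Conditions: VO(acac)2 (2 mol %), t-BuOOH, CH2Cl2, 0 °C to 23 °C
Reagents that add atoms: tert-butyl hydroperoxide CC(C)(C)OO
Why: Hydroxyl-directed vanadium-catalysed epoxidation (Sharpless–Michaelson type): the vanadate ester of the allylic alcohol delivers oxygen to the alkene face syn to the hydroxyl, which fixes both oxirane carbons relative to the CBS-set carbinol.

Step 7
Reactants: 11 (1R,2R,5S)-1-methyl-6-oxabicyclo[3.1.0]hexan-2-ol
Product: 12 (1S,5S)-1-methyl-6-oxabicyclo[3.1.0]hexan-2-one
Conditions: (n-Pr4N)RuO4 (5 mol %), N-methylmorpholine N-oxide, 4 Å molecular sieves, CH2Cl2, 0 °C to 23 °C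
Reagents that add atoms: none
Why: Ley–Griffith oxidation of the secondary alcohol under neutral conditions gives the α,β-epoxy ketone; the oxirane stereocenters cannot epimerise because the α-carbon is quaternary.

Step 8
Reactants: 12 (1S,5S)-1-methyl-6-oxabicyclo[3.1.0]hexan-2-one; 13 dibromomethane
Product: 18 (1S,6S)-1-methyl-7-oxabicyclo[4.1.0]hept-3-en-2-one, via dibromomethyllithium 14 (not isolated), via lithium dibromomethyl carbinolate 15 (not isolated), via lithium β-oxido carbenoid 16 (not isolated), via ring-expanded lithium enolate 17 (not isolated)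
Conditions: lithium 2,2,6,6-tetramethylpiperidide added to 12 and 13, THF, −78 °C; n-BuLi, −95 to 0 °C; then PhS(Cl)=N-t-Bu, −78 °C
Reagents that add atoms: none
Why: Proposed new method: dibromomethyllithium adds to the ketone, bromine–lithium exchange turns the adduct into a β-oxido carbenoid, and the unsubstituted ring CH2 (not the inductively deactivated oxirane carbon) undergoes the 1,2-shift with loss of LiBr to give the six-membered lithium enolate regiospecifically on the inserted carbon, which is then dehydrogenated in the same flask by S-sulfinimidoyl transfer and syn-elimination to the enone with no stereocenter touched; the closest known reactions are the Nozaki–Yamamoto β-oxido carbenoid ring enlargement of cycloalkanones and the Mukaiyama dehydrogenation of lithium enolates with N-tert-butylbenzenesulfinimidoyl chloride, neither shown on an α,β-epoxy ketone nor joined in one flask.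

Step 9
Reactants: 18 (1S,6S)-1-methyl-7-oxabicyclo[4.1.0]hept-3-en-2-one; 8 triethyl{[(3R)-6-methyl-2-(4,4,5,5-tetramethyl-1,3,2-dioxaborolan-2-yl)hepta-1,5-dien-3-yl]oxy}silane
Product: 19 (1S,4R,6S)-1-methyl-4-[(3R)-6-methyl-3-(triethylsilyloxy)hepta-1,5-dien-2-yl]-7-oxabicyclo[4.1.0]heptan-2-one
Conditions: [Rh(OH)((R)-binap)]2 (3 mol %), 8 (1.5 equiv.), dioxane/H2O 10:1, 35 °C, no added base
Reagents that add atoms: none
Why: Hayashi–Miyaura rhodium-catalysed asymmetric 1,4-addition: the (R)-BINAP alkenylrhodium species (the ligand enantiomer that gives (R)-3-arylcyclohexanones) adds to the face of the nearly planar epoxy enone that carries the oxirane oxygen, so the catalyst sets C4 with the side chain cis to the oxirane, while base-free conditions avoid vinylogous enolisation of 18.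

Step 10
Reactants: 19 (1S,4R,6S)-1-methyl-4-[(3R)-6-methyl-3-(triethylsilyloxy)hepta-1,5-dien-2-yl]-7-oxabicyclo[4.1.0]heptan-2-one
Product: 21 (1S,3S,4S,6S)-3-hydroxy-1-methyl-4-[(3R)-6-methyl-3-(triethylsilyloxy)hepta-1,5-dien-2-yl]-7-oxabicyclo[4.1.0]heptan-2-one, via potassium enolate 20 (not isolated)
Conditions: KN(SiMe3)2, THF, −78 °C; 2-(phenylsulfonyl)-3-phenyloxaziridine, −78 °C; aq. NH4Cl
Reagents that add atoms: 2-(phenylsulfonyl)-3-phenyloxaziridine O=S(=O)(N1OC1c1ccccc1)c1ccccc1
Why: Davis oxidation of the only possible enolate (the other α-carbon is the quaternary oxirane carbon): the oxaziridine transfers oxygen to C3 on the face opposite both the adjacent alkenyl group at C4 and the oxirane oxygen, giving the 3,4-trans hydroxy ketone.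

Step 11
Reactants: 21 (1S,3S,4S,6S)-3-hydroxy-1-methyl-4-[(3R)-6-methyl-3-(triethylsilyloxy)hepta-1,5-dien-2-yl]-7-oxabicyclo[4.1.0]heptan-2-one; 22 3-methylbut-2-enoyl chloride
Product: 23 (1S,3S,4S,6S)-1-methyl-4-[(3R)-6-methyl-3-(triethylsilyloxy)hepta-1,5-dien-2-yl]-2-oxo-7-oxabicyclo[4.1.0]heptan-3-yl 3-methylbut-2-enoate
Conditions: pyridine, DMAP (cat.), CH2Cl2, 0 °C
Reagents that add atoms: none
Why: DMAP-catalysed acylation of the α-hydroxy ketone by the acid chloride under mild pyridine conditions that neither epimerise C3 nor deconjugate the senecioyl group; configuration is retained.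

Step 12
Reactants: 23 (1S,3S,4S,6S)-1-methyl-4-[(3R)-6-methyl-3-(triethylsilyloxy)hepta-1,5-dien-2-yl]-2-oxo-7-oxabicyclo[4.1.0]heptan-3-yl 3-methylbut-2-enoate
Product: 25 (1S,3S,4S,6S)-4-[(3R)-3-acetoxy-6-methylhepta-1,5-dien-2-yl]-1-methyl-2-oxo-7-oxabicyclo[4.1.0]heptan-3-yl 3-methylbut-2-enoate, via desilylated allylic alcohol 24 (not isolated)
Conditions: HF·pyridine, pyridine, THF, 0 °C; then Ac2O, DMAP, 0 to 23 °C
Reagents that add atoms: acetic anhydride CC(=O)OC(C)=O
Why: Pyridine-buffered fluoride cleavage of the triethylsilyl ether (tolerated by the α,β-epoxy ketone and the ester) followed by DMAP-catalysed acetylation of the freed allylic alcohol, both with retention, gives the target.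

## Compound list

1 | 4-methylpent-3-en-1-ol | CC(C)=CCCO | starting material
2 | 4-methylpent-3-enal | CC(C)=CCC=O | intermediate
3 | ethynyltrimethylsilane | C#C[Si](C)(C)C | starting material
4 | methyl[(trimethylsilyl)ethynyl]zinc | C[Zn]C#C[Si](C)(C)C | intermediate
5 | (3R)-6-methyl-1-(trimethylsilyl)hept-5-en-1-yn-3-ol | C[Si](C)(C)C#C[C@@H](CC=C(C)C)O | intermediate
6 | (3R)-6-methylhept-5-en-1-yn-3-ol | C#C[C@@H](CC=C(C)C)O | intermediate
7 | triethyl{[(3R)-6-methylhept-5-en-1-yn-3-yl]oxy}silane | C#C[C@@H](CC=C(C)C)O[Si](CC)(CC)CC | intermediate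
8 | triethyl{[(3R)-6-methyl-2-(4,4,5,5-tetramethyl-1,3,2-dioxaborolan-2-yl)hepta-1,5-dien-3-yl]oxy}silane | C=C(B1OC(C)(C)C(C)(C)O1)[C@@H](CC=C(C)C)O[Si](CC)(CC)CC | intermediate
9 | 2-methylcyclopent-2-en-1-one | CC1=CCCC1=O | starting material
10 | (1R)-2-methylcyclopent-2-en-1-ol | O[C@@H]1CCC=C1C | intermediate
11 | (1R,2R,5S)-1-methyl-6-oxabicyclo[3.1.0]hexan-2-ol | O[C@@H]1CC[C@@H]2O[C@]12C | intermediate
12 | (1S,5S)-1-methyl-6-oxabicyclo[3.1.0]hexan-2-one | O=C1CC[C@@H]2O[C@]12C | intermediate
13 | dibromomethane | BrCBr | starting material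
14 | dibromomethyllithium | [Li]C(Br)Br | intermediate
15 | lithium (1S,5S)-2-(dibromomethyl)-1-methyl-6-oxabicyclo[3.1.0]hexan-2-olate (carbinol configuration not controlled) | [Li+].[O-]C1(C(Br)Br)CC[C@@H]2O[C@]12C | intermediate
16 | lithium (1S,5S)-2-[bromo(lithio)methyl]-1-methyl-6-oxabicyclo[3.1.0]hexan-2-olate | [Li+].[O-]C1(C([Li])Br)CC[C@@H]2O[C@]12C | intermediate
17 | lithium (1S,6S)-1-methyl-7-oxabicyclo[4.1.0]hept-2-en-2-olate | [Li+].[O-]C1=CCC[C@@H]2O[C@]12C | intermediate
18 | (1S,6S)-1-methyl-7-oxabicyclo[4.1.0]hept-3-en-2-one | O=C1C=CC[C@@H]2O[C@]12C | intermediate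
19 | (1S,4R,6S)-1-methyl-4-[(3R)-6-methyl-3-(triethylsilyloxy)hepta-1,5-dien-2-yl]-7-oxabicyclo[4.1.0]heptan-2-one | C=C([C@@H](CC=C(C)C)O[Si](CC)(CC)CC)[C@@H]1C[C@@H]2O[C@]2(C)C(=O)C1 | intermediate
20 | potassium (1S,4R,6S)-1-methyl-4-[(3R)-6-methyl-3-(triethylsilyloxy)hepta-1,5-dien-2-yl]-7-oxabicyclo[4.1.0]hept-2-en-2-olate | C=C([C@@H](CC=C(C)C)O[Si](CC)(CC)CC)[C@@H]1C[C@@H]2O[C@]2(C)C([O-])=C1.[K+] | intermediate
21 | (1S,3S,4S,6S)-3-hydroxy-1-methyl-4-[(3R)-6-methyl-3-(triethylsilyloxy)hepta-1,5-dien-2-yl]-7-oxabicyclo[4.1.0]heptan-2-one | C=C([C@@H](CC=C(C)C)O[Si](CC)(CC)CC)[C@@H]1C[C@@H]2O[C@]2(C)C(=O)[C@H]1O | intermediate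
22 | 3-methylbut-2-enoyl chloride | CC(C)=CC(Cl)=O | starting material
23 | (1S,3S,4S,6S)-1-methyl-4-[(3R)-6-methyl-3-(triethylsilyloxy)hepta-1,5-dien-2-yl]-2-oxo-7-oxabicyclo[4.1.0]heptan-3-yl 3-methylbut-2-enoate | C=C([C@@H](CC=C(C)C)O[Si](CC)(CC)CC)[C@@H]1C[C@@H]2O[C@]2(C)C(=O)[C@H]1OC(=O)C=C(C)C | intermediate
24 | (1S,3S,4S,6S)-4-[(3R)-3-hydroxy-6-methylhepta-1,5-dien-2-yl]-1-methyl-2-oxo-7-oxabicyclo[4.1.0]heptan-3-yl 3-methylbut-2-enoate | C=C([C@@H](CC=C(C)C)O)[C@@H]1C[C@@H]2O[C@]2(C)C(=O)[C@H]1OC(=O)C=C(C)C | intermediate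
25 | (1S,3S,4S,6S)-4-[(3R)-3-acetoxy-6-methylhepta-1,5-dien-2-yl]-1-methyl-2-oxo-7-oxabicyclo[4.1.0]heptan-3-yl 3-methylbut-2-enoate (CNP0168401.1) | C=C([C@@H](CC=C(C)C)OC(C)=O)[C@@H]1C[C@@H]2O[C@]2(C)C(=O)[C@H]1OC(=O)C=C(C)C | target

## Step count and risks

Total step count: 12. Longest linear sequence: 8 (steps 1–4 or steps 5–8, then steps 9–12).

Three steps are most likely to fail.

Step 8, the proposed new ring expansion, is the first. The oxirane carbon could migrate instead of the CH2, the hindered amide could enolise 12 before the carbenoid adds, or the base-sensitive enone 18 could be lost in the flask. The fallback is known Ito–Saegusa chemistry; it sets out from 12 and comes back at 18. Ketone 12 is converted with LiN(i-Pr)2 and Me3SiCl (THF, −78 °C) into the silyl enol ether trimethyl{[(1S,5S)-1-methyl-6-oxabicyclo[3.1.0]hex-2-en-2-yl]oxy}silane F1, which can only form on the CH2 side. Cyclopropanation with Et2Zn and CH2I2 gives the siloxycyclopropane trimethyl[(2-methyl-3-oxatricyclo[4.1.0.0(2,4)]hept-1-yl)oxy]silane F2. FeCl3 in DMF at 0 °C opens the internal cyclopropane bond by one-electron oxidation to the ring-expanded β-chloro ketone (1S,6S)-4-chloro-1-methyl-7-oxabicyclo[4.1.0]heptan-2-one F3. NaOAc in MeOH at 23 °C removes HCl and gives 18. The regiochemistry is fixed by the position of the enol ether and the mechanism is a radical ring opening, not a carbenoid shift.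

Step 9, the rhodium addition, is the second. The catalyst has to override the substrate's likely preference for attack anti to the oxirane oxygen, and 18 isomerises under base. The fallback sets out from 18 (with 8) and comes back at 19. The oxirane of 18 is first opened with MgBr2·OEt2 (Et2O, 0 °C; bromide attacks the β-carbon with inversion) to the trans-bromohydrin (5R,6R)-5-bromo-6-hydroxy-6-methylcyclohex-2-en-1-one F4, whose bromine now sits on the face that must stay free. The same [Rh(OH)((R)-binap)]2 addition of 8 then runs with substrate and catalyst matched (attack trans to the substituent at C5, the usual outcome for 5-substituted cyclohexenones) and gives (2R,3R,5S)-3-bromo-2-hydroxy-2-methyl-5-[(3R)-6-methyl-3-(triethylsilyloxy)hepta-1,5-dien-2-yl]cyclohexan-1-one F5. K2CO3 in MeOH at 0 °C closes the oxirane again by displacement of bromide and gives 19. Control thus moves from the catalyst working against the oxirane to a temporary directing group.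

Step 2, the asymmetric alkynylation, is the third. The enolisable β,γ-unsaturated aldehyde may isomerise or self-condense, and the ee may be modest. The fallback sets out from 2 and 3 and comes back at 5. Compound 3 is deprotonated with n-BuLi (THF, −78 °C) to lithium (trimethylsilyl)acetylide F6, which adds to 2 to give racemic 6-methyl-1-(trimethylsilyl)hept-5-en-1-yn-3-ol F7. Dess–Martin oxidation gives the ynone 6-methyl-1-(trimethylsilyl)hept-5-en-1-yn-3-one F8. Noyori transfer hydrogenation with RuCl[(R,R)-TsDPEN](p-cymene) in i-PrOH at 23 °C gives 5, which is desilylated to 6 as in step 2. The stereocenter is then set by asymmetric reduction instead of asymmetric addition.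

## Further compounds

F1 | step 8 | trimethyl{[(1S,5S)-1-methyl-6-oxabicyclo[3.1.0]hex-2-en-2-yl]oxy}silane | C[Si](C)(C)OC1=CC[C@@H]2O[C@]12C
F2 | step 8 | trimethyl[(2-methyl-3-oxatricyclo[4.1.0.0(2,4)]hept-1-yl)oxy]silane (siloxycyclopropane, cyclopropane face not controlled) | C[Si](C)(C)OC13CC3C[C@@H]2O[C@]12C
F3 | step 8 | (1S,6S)-4-chloro-1-methyl-7-oxabicyclo[4.1.0]heptan-2-one (C4 epimers) | O=C1CC(Cl)C[C@@H]2O[C@]12C
F4 | step 9 | (5R,6R)-5-bromo-6-hydroxy-6-methylcyclohex-2-en-1-one | C[C@]1(O)[C@H](Br)CC=CC1=O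
F5 | step 9 | (2R,3R,5S)-3-bromo-2-hydroxy-2-methyl-5-[(3R)-6-methyl-3-(triethylsilyloxy)hepta-1,5-dien-2-yl]cyclohexan-1-one | C=C([C@@H](CC=C(C)C)O[Si](CC)(CC)CC)[C@@H]1C[C@@H](Br)[C@](C)(O)C(=O)C1
F6 | step 2 | lithium (trimethylsilyl)acetylide | [Li]C#C[Si](C)(C)C
F7 | step 2 | rac-6-methyl-1-(trimethylsilyl)hept-5-en-1-yn-3-ol | C[Si](C)(C)C#CC(O)CC=C(C)C
F8 | step 2 | 6-methyl-1-(trimethylsilyl)hept-5-en-1-yn-3-one | C[Si](C)(C)C#CC(=O)CC=C(C)C
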